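**Retrosynthetic overview**
1. The target is reached from its 7‑methylidene analogue; the last stereocentre (C7) is set by thermodynamically controlled reduction of the exocyclic C=CH2.
2. The C5–C6 bond of the seven‑membered ring comes from a biaryl phenol carrying a 2‑substituted allylsilane, by a one‑pot oxidative dearomatisation in which two rings close in sequence.
3. Order of ring formation: both benzene rings are bought; in the key pot a five‑membered spiro‑ether closes first (transient), then the seven‑membered carbocycle; the dienone ring arises by dearomatisation in the same operation.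
4. The biaryl bond comes from a Suzuki–Miyaura coupling of an ortho‑bromo aryl carbinol with a commercial 4‑hydroxyaryl boronate.
5. The allylsilane comes from an ester (twofold silylmethyl addition, Peterson elimination); C9 and C8 come from an Evans syn‑aldol reaction.

Assumption: locants follow the benzo[7]annulene skeleton of the target (C5 spiro carbon, C6 CH2, C7 and C8 methyl‑bearing carbons, C9 carbinol carbon); the SMILES corresponds to (7R,8S,9R), with 9‑OH trans to 8‑CH3 and 8‑CH3 trans to 7‑CH3. Abbreviations: SPhos = 2‑dicyclohexylphosphino‑2',6'‑dimethoxybiphenyl; dpm = 2,2,6,6‑tetramethylheptane‑3,5‑dionate; nbd = norbornadiene; dppb = 1,4‑bis(diphenylphosphino)butane; dba = dibenzylideneacetone.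

**Step 1**
Reactants: 1 2-bromo-3,4,5-trimethoxybenzaldehyde; 2 (R)-4-benzyl-3-propanoyl-1,3-oxazolidin-2-one
Product: 3 (R)-4-benzyl-3-[(2R,3R)-3-(2-bromo-3,4,5-trimethoxyphenyl)-3-hydroxy-2-methylpropanoyl]-1,3-oxazolidin-2-one
Conditions: Bu2BOTf, iPr2NEt, CH2Cl2, −78 → 0 °C; then H2O2, MeOH, pH 7 buffer
Reagents that add atoms: none
Why: Evans syn‑aldol reaction: the (Z)‑boron enolate of 2 adds through a Zimmerman–Traxler chair in which the (R)‑benzyl group shields one enolate face, which sets the carbinol carbon (future C9, R) and the methyl‑bearing carbon (future C8) in the syn relationship of the target.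

**Step 2**
Reactants: 3 (R)-4-benzyl-3-[(2R,3R)-3-(2-bromo-3,4,5-trimethoxyphenyl)-3-hydroxy-2-methylpropanoyl]-1,3-oxazolidin-2-one
Product: 4 methyl (2R,3R)-3-(2-bromo-3,4,5-trimethoxyphenyl)-3-hydroxy-2-methylpropanoate
Conditions: NaOMe (0.2 equiv), MeOH/CH2Cl2, −10 °C
Reagents that add atoms: methanol, CO
Why: Transesterification: methoxide attacks the more electrophilic exocyclic carbonyl and releases the auxiliary, and the short, cold reaction avoids retro‑aldol cleavage or epimerisation of the two stereocentres.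

**Step 3**
Reactants: 4 methyl (2R,3R)-3-(2-bromo-3,4,5-trimethoxyphenyl)-3-hydroxy-2-methylpropanoate
Product: 6 (1R,2S)-1-(2-bromo-3,4,5-trimethoxyphenyl)-2-methyl-3-[(trimethylsilyl)methyl]but-3-en-1-ol, via bis(silylmethyl) carbinol 5 (not isolated)
Conditions: Me3SiCH2MgCl, CeCl3, THF, −78 → 20 °C; then SiO2, CH2Cl2
Reagents that add atoms: (trimethylsilyl)methylmagnesium chloride, C[Si](C)(C)C[Mg]Cl
Why: Twofold addition of the weakly basic organocerium reagent to the ester gives the bis(β‑silyl) tertiary carbinol 5, and Peterson elimination of Me3SiOH on silica gives the 2‑substituted allylsilane (ester‑to‑allylsilane conversion); the stereocentres are not touched.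

**Step 4**
Reactants: 6 (1R,2S)-1-(2-bromo-3,4,5-trimethoxyphenyl)-2-methyl-3-[(trimethylsilyl)methyl]but-3-en-1-ol; 7 2,6-dimethoxy-4-(4,4,5,5-tetramethyl-1,3,2-dioxaborolan-2-yl)phenol
Product: 8 4-{6-[(1R,2S)-1-hydroxy-2-methyl-3-[(trimethylsilyl)methyl]but-3-en-1-yl]-2,3,4-trimethoxyphenyl}-2,6-dimethoxyphenol
Conditions: Pd(OAc)2 (3 mol%), SPhos, K3PO4, toluene/H2O, 90 °C
Reagents that add atoms: none
Why: Suzuki–Miyaura coupling with SPhos, which couples doubly ortho‑substituted aryl bromides; the free phenol, the secondary alcohol and the allylsilane tolerate the aqueous phosphate conditions and no stereocentre is involved.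

**Step 5 (key step)**
Reactants: 8 4-{6-[(1R,2S)-1-hydroxy-2-methyl-3-[(trimethylsilyl)methyl]but-3-en-1-yl]-2,3,4-trimethoxyphenyl}-2,6-dimethoxyphenol
Product: 10 (8S,9R)-9-hydroxy-2,3,3',4,5'-pentamethoxy-8-methyl-7-methylidene-6,7,8,9-tetrahydrospiro[benzo[7]annulene-5,1'-cyclohexa[2,5]dien]-4'-one, via spiro-ether 9 (not isolated)
Conditions: PhI(OAc)2, CH2Cl2/(CF3)2CHOH, −20 °C; then BF3·OEt2 (0.3 equiv), −40 → 0 °C
Reagents that add atoms: none
Why: Proposed new method: PhI(OAc)2 oxidises the phenol to a 4‑aryl phenoxenium ion that has no benzylic hydrogen (so no quinone methide can form) and is trapped first by the free benzylic hydroxyl in a fast 5‑exo closure to spiro‑ether 9 (oxidative spiro‑etherification, known); BF3·OEt2 then re‑ionises this doubly allylic, aryl‑stabilised C–O bond and the allylsilane captures the cation irreversibly at the para carbon through its CH2 terminus (intramolecular Hosomi–Sakurai allylation of a quinol ether or quinone ketal is the closest known reaction type), which closes the seven‑membered ring, frees the alcohol and leaves the exocyclic methylidene after loss of the silyl group; no new stereocentre forms because the spiro carbon carries two identical dienone arms.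

**Step 6**
Reactants: 10 (8S,9R)-9-hydroxy-2,3,3',4,5'-pentamethoxy-8-methyl-7-methylidene-6,7,8,9-tetrahydrospiro[benzo[7]annulene-5,1'-cyclohexa[2,5]dien]-4'-one
Product: 11 (7R,8S,9R)-9-hydroxy-2,3,3',4,5'-pentamethoxy-7,8-dimethyl-6,7,8,9-tetrahydrospiro[benzo[7]annulene-5,1'-cyclohexa[2,5]dien]-4'-one
Conditions: Mn(dpm)3 (10 mol%), PhSiH3, tBuOOH, iPrOH, 22 °C
Reagents that add atoms: none
Why: Metal‑hydride hydrogen‑atom‑transfer (HAT) hydrogenation: H• goes to the exocyclic CH2 (the most accessible, electron‑neutral alkene, whereas the dienone C=C bonds are electron‑poor and flanked by the quaternary spiro carbon), and the tertiary C7 radical then takes up hydrogen to give the thermodynamically preferred all‑pseudo‑equatorial arrangement, which sets C7 (R) with the new methyl trans to the C8 methyl and cis to the C9 hydroxyl.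

**Compound list**
1 | 2-bromo-3,4,5-trimethoxybenzaldehyde | O=Cc1cc(OC)c(OC)c(OC)c1Br | starting material
2 | (R)-4-benzyl-3-propanoyl-1,3-oxazolidin-2-one | CCC(=O)N1[C@H](Cc2ccccc2)COC1=O | starting material
3 | (R)-4-benzyl-3-[(2R,3R)-3-(2-bromo-3,4,5-trimethoxyphenyl)-3-hydroxy-2-methylpropanoyl]-1,3-oxazolidin-2-one | O=C1OC[C@@H](Cc2ccccc2)N1C(=O)[C@H](C)[C@@H](O)c1cc(OC)c(OC)c(OC)c1Br | intermediate
4 | methyl (2R,3R)-3-(2-bromo-3,4,5-trimethoxyphenyl)-3-hydroxy-2-methylpropanoate | COC(=O)[C@H](C)[C@@H](O)c1cc(OC)c(OC)c(OC)c1Br | intermediate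
5 | (1R,2R)-1-(2-bromo-3,4,5-trimethoxyphenyl)-2-methyl-4-(trimethylsilyl)-3-[(trimethylsilyl)methyl]butane-1,3-diol | C[Si](C)(C)CC(O)(C[Si](C)(C)C)[C@H](C)[C@@H](O)c1cc(OC)c(OC)c(OC)c1Br | intermediate
6 | (1R,2S)-1-(2-bromo-3,4,5-trimethoxyphenyl)-2-methyl-3-[(trimethylsilyl)methyl]but-3-en-1-ol | C=C(C[Si](C)(C)C)[C@H](C)[C@@H](O)c1cc(OC)c(OC)c(OC)c1Br | intermediate
7 | 2,6-dimethoxy-4-(4,4,5,5-tetramethyl-1,3,2-dioxaborolan-2-yl)phenol | COc1cc(B2OC(C)(C)C(C)(C)O2)cc(OC)c1O | starting material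
8 | 4-{6-[(1R,2S)-1-hydroxy-2-methyl-3-[(trimethylsilyl)methyl]but-3-en-1-yl]-2,3,4-trimethoxyphenyl}-2,6-dimethoxyphenol | C=C(C[Si](C)(C)C)[C@H](C)[C@@H](O)c1cc(OC)c(OC)c(OC)c1-c1cc(OC)c(O)c(OC)c1 | intermediate
9 | (3'R)-3,5,5',6',7'-pentamethoxy-3'-{(2S)-3-[(trimethylsilyl)methyl]but-3-en-2-yl}-3'H-spiro[cyclohexa-2,5-diene-1,1'-[2]benzofuran]-4-one | COC1=CC2(C=C(OC)C1=O)O[C@H]([C@@H](C)C(=C)C[Si](C)(C)C)c1cc(OC)c(OC)c(OC)c12 | intermediate
10 | (8S,9R)-9-hydroxy-2,3,3',4,5'-pentamethoxy-8-methyl-7-methylidene-6,7,8,9-tetrahydrospiro[benzo[7]annulene-5,1'-cyclohexa[2,5]dien]-4'-one | COC1=CC2(C=C(OC)C1=O)CC(=C)[C@H](C)[C@@H](O)c1cc(OC)c(OC)c(OC)c12 | intermediate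
11 | (7R,8S,9R)-9-hydroxy-2,3,3',4,5'-pentamethoxy-7,8-dimethyl-6,7,8,9-tetrahydrospiro[benzo[7]annulene-5,1'-cyclohexa[2,5]dien]-4'-one (CNP0288561.1) | COC1=CC2(C=C(OC)C1=O)C[C@@H](C)[C@H](C)[C@@H](O)c1cc(OC)c(OC)c(OC)c12 | target

**Total step count:** 6. **Longest linear sequence:** 6 (from 1).

**Three steps most likely to fail, with fallbacks**

Step 5 is the most exposed. Spiro‑ether 9 may not re‑open productively, it may ionise instead at the benzylic C–O bond and erode C9, or the acidic medium may protodesilylate the allylsilane. The fallback keeps the hydroxyl out of the cation chemistry and sets out from 6. Silylation with tBuMe2SiOTf and 2,6‑lutidine gives tert-butyl{[(1R,2S)-1-(2-bromo-3,4,5-trimethoxyphenyl)-2-methyl-3-[(trimethylsilyl)methyl]but-3-en-1-yl]oxy}dimethylsilane F1. Coupling with 7 under the conditions of step 4 gives 4-{6-[(1R,2S)-1-{[tert-butyl(dimethyl)silyl]oxy}-2-methyl-3-[(trimethylsilyl)methyl]but-3-en-1-yl]-2,3,4-trimethoxyphenyl}-2,6-dimethoxyphenol F2. Oxidation with PhI(OAc)2 in (CF3)2CHOH then leaves the allylsilane as the only internal nucleophile (direct oxidative Hosomi–Sakurai spirocyclisation) and gives (8S,9R)-9-{[tert-butyl(dimethyl)silyl]oxy}-2,3,3',4,5'-pentamethoxy-8-methyl-7-methylidene-6,7,8,9-tetrahydrospiro[benzo[7]annulene-5,1'-cyclohexa[2,5]dien]-4'-one F3. Bu4NF removes the silyl ether and the route is rejoined at 10.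

Step 6 may reduce a dienone C=C bond or give the 7‑epimer, because kinetic reagents and hydroxyl‑directed catalysts would deliver hydrogen to the wrong face. The fallback sets C7 on the open chain before any ring is closed and sets out from 6. A fluoride‑promoted, palladium‑catalysed allyl–aryl coupling of the allylsilane (Pd2(dba)3, Bu4NF, THF; Hiyama type, with the external aryl iodide reacting faster than the hindered internal bromide) with 4‑iodo‑2,6‑dimethoxyphenol gives 4-[(3S,4R)-4-(2-bromo-3,4,5-trimethoxyphenyl)-4-hydroxy-3-methyl-2-methylidenebutyl]-2,6-dimethoxyphenol F4. Hydroxyl‑directed hydrogenation with [Rh(nbd)(dppb)]BF4 and H2 (chelate control, with 1,2‑allylic strain keeping the C8 methyl away from the benzylic arm) gives 4-[(2R,3S,4R)-4-(2-bromo-3,4,5-trimethoxyphenyl)-4-hydroxy-2,3-dimethylbutyl]-2,6-dimethoxyphenol F5. A palladium‑catalysed arylative dearomatisation of the phenol by the aryl bromide (Pd2(dba)3, SPhos, K2CO3, dioxane) then closes ring B and arrives directly at 11.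

Step 3 may stall at the ketone stage, or the magnesium aldolate may undergo retro‑aldol cleavage. The fallback builds the allylsilane one carbon at a time and sets out from 4. Me(MeO)NH·HCl with iPrMgCl gives the Weinreb amide (2R,3R)-3-(2-bromo-3,4,5-trimethoxyphenyl)-3-hydroxy-N-methoxy-N,2-dimethylpropanamide F6. Me3SiCH2Li gives the α‑silyl ketone (3R,4R)-4-(2-bromo-3,4,5-trimethoxyphenyl)-4-hydroxy-3-methyl-1-(trimethylsilyl)butan-2-one F7. Wittig methylenation with Ph3P=CH2 comes back to 6.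

**Further compounds**
F1 | step 5 | tert-butyl{[(1R,2S)-1-(2-bromo-3,4,5-trimethoxyphenyl)-2-methyl-3-[(trimethylsilyl)methyl]but-3-en-1-yl]oxy}dimethylsilane | C=C(C[Si](C)(C)C)[C@H](C)[C@@H](O[Si](C)(C)C(C)(C)C)c1cc(OC)c(OC)c(OC)c1Br
F2 | step 5 | 4-{6-[(1R,2S)-1-{[tert-butyl(dimethyl)silyl]oxy}-2-methyl-3-[(trimethylsilyl)methyl]but-3-en-1-yl]-2,3,4-trimethoxyphenyl}-2,6-dimethoxyphenol | C=C(C[Si](C)(C)C)[C@H](C)[C@@H](O[Si](C)(C)C(C)(C)C)c1cc(OC)c(OC)c(OC)c1-c1cc(OC)c(O)c(OC)c1
F3 | step 5 | (8S,9R)-9-{[tert-butyl(dimethyl)silyl]oxy}-2,3,3',4,5'-pentamethoxy-8-methyl-7-methylidene-6,7,8,9-tetrahydrospiro[benzo[7]annulene-5,1'-cyclohexa[2,5]dien]-4'-one | COC1=CC2(C=C(OC)C1=O)CC(=C)[C@H](C)[C@@H](O[Si](C)(C)C(C)(C)C)c1cc(OC)c(OC)c(OC)c12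
F4 | step 6 | 4-[(3S,4R)-4-(2-bromo-3,4,5-trimethoxyphenyl)-4-hydroxy-3-methyl-2-methylidenebutyl]-2,6-dimethoxyphenol | C=C(Cc1cc(OC)c(O)c(OC)c1)[C@H](C)[C@@H](O)c1cc(OC)c(OC)c(OC)c1Br
F5 | step 6 | 4-[(2R,3S,4R)-4-(2-bromo-3,4,5-trimethoxyphenyl)-4-hydroxy-2,3-dimethylbutyl]-2,6-dimethoxyphenol | COc1cc(C[C@@H](C)[C@H](C)[C@@H](O)c2cc(OC)c(OC)c(OC)c2Br)cc(OC)c1O
F6 | step 3 | (2R,3R)-3-(2-bromo-3,4,5-trimethoxyphenyl)-3-hydroxy-N-methoxy-N,2-dimethylpropanamide | CON(C)C(=O)[C@H](C)[C@@H](O)c1cc(OC)c(OC)c(OC)c1Br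
F7 | step 3 | (3R,4R)-4-(2-bromo-3,4,5-trimethoxyphenyl)-4-hydroxy-3-methyl-1-(trimethylsilyl)butan-2-one | C[Si](C)(C)CC(=O)[C@H](C)[C@@H](O)c1cc(OC)c(OC)c(OC)c1Br
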